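**Strategy.** The route rests on opening the dihydrofuran ring of the 2,3-dihydrobenzofuran at O1–C2 and cutting the side chain at C1'–C2'. These two bonds sit on the adjacent stereocentres C2 and C1', so one palladium-catalysed oxidative cyclisation–methoxycarbonylation of an alkene adds the ring oxygen and the future CH2O carbon, closes the five-membered ring and sets both centres: alkene geometry fixes the relative, a chiral bis(oxazoline) the absolute configuration. The precursor is methyl 3-[(2E)-but-2-en-1-yl]-4-hydroxybenzoate, two steps from methyl 4-hydroxybenzoate. Reduction, benzylic oxidation, Mitsunobu coumaroylation and a Knoevenagel–Doebner condensation then finish the target without protecting groups.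

Key step: step 3

Locants: dihydrobenzofuran O1, C2, C3, C5; side chain C1' (the CH bearing CH3) and C2' (the CH2O carbon).

Stereochemical bookkeeping: anti addition of O1 and palladium across the E-alkene, followed by CO insertion with retention, gives the (2S,2'R)-diester. This has the same spatial arrangement as the (2S,1'S) target; the C1' descriptor changes only because CO2CH3 outranks C2 whereas CH2O does not.

Assumption: the sense of facial induction of the bis(oxazoline) on this substrate cannot be predicted with confidence, so the route is written with the (S,S)-ligand, and its equally available (R,R)-antipode is used instead if a pilot run shows oxygen delivery to the Re face of C2.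

**Route**

Step 1
Reactants: 1 methyl 4-hydroxybenzoate; 2 but-3-en-2-ol (racemic)
Product: 3 methyl 4-(but-3-en-2-yloxy)benzoate (racemic)
Conditions: PPh3 (1.2 equiv), DIAD (1.2 equiv), THF, 0 °C to rt
Reagents that add atoms: none
Why: Mitsunobu etherification: the acidic para-ester phenol is a good pronucleophile and displaces the activated secondary allylic alcohol by SN2 at carbon; the ether stereocentre is formed racemic, which is immaterial because it is destroyed in step 2.

Step 2
Reactants: 3 methyl 4-(but-3-en-2-yloxy)benzoate
Product: 5 methyl 3-[(2E)-but-2-en-1-yl]-4-hydroxybenzoate, via ortho-dienone 4 (not isolated)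
Conditions: N,N-diethylaniline, 180–190 °C; recrystallisation (or AgNO3-impregnated silica) to remove any Z isomer
Reagents that add atoms: none
Why: Aromatic Claisen rearrangement: the [3,3]-shift runs through a chair transition state with the α-methyl group equatorial, which should give the E-alkene in dienone 4 (whose stereocentre is lost on tautomerisation to phenol 5), both ortho positions are equivalent and the para position is blocked, and the basic solvent suppresses acid-induced cyclisation of the product.

Step 3
Reactants: 5 methyl 3-[(2E)-but-2-en-1-yl]-4-hydroxybenzoate; 6 carbon monoxide; 7 methanol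
Product: 10 methyl (2S)-2-[(2R)-1-methoxy-1-oxopropan-2-yl]-2,3-dihydro-1-benzofuran-5-carboxylate, via alkylpalladium species 8 (not isolated), via acylpalladium species 9 (not isolated)
Conditions: Pd(OCOCF3)2 (10 mol %), 2,2'-(propane-2,2-diyl)bis[(4S)-4-phenyl-4,5-dihydro-1,3-oxazole] (12 mol %), p-benzoquinone (1.5 equiv), CO (1 atm), MeOH/CH2Cl2, 0 °C to rt
Reagents that add atoms: none
Why: The cationic divalent palladium–bis(oxazoline) complex, carrying CO, binds the E-alkene of 5 and the phenol oxygen attacks C2 from the face opposite the metal (anti-oxypalladation) to give σ-alkylpalladium 8; CO then inserts into the C1'–Pd bond with retention to give acylpalladium 9, methanolysis releases 10 together with zerovalent palladium, and p-benzoquinone returns the metal to the divalent state. The closest known reaction type is the oxidative alkoxypalladation–methoxycarbonylation of hydroxy alkenes (a Wacker-type cyclisation terminated by carbonylation), which is stereospecifically anti on internal alkenes under CO and has enantioselective trifluoroacetate/bis(oxazoline)/benzoquinone variants on alkenyl phenols; the same catalyst system is also expected to add anti across tethered alkynes. The dihydrofuran ring closes by 5-exo-trig attack of O1 on C2. The relative configuration of C2 and C1' is controlled by the E geometry of the alkene combined with anti addition and retentive CO insertion (O1 and the C1' methyl end up syn along the C3–C2–C1'–C2' chain), and the absolute configuration by the ligand, which must hold palladium on the face that leaves the Si face of C2 open to oxygen (2S). The step needs 5-exo over 6-endo closure, secured by the single benzylic carbon between ring and alkene; CO capture over β-hydride elimination to the 2-vinyl compound, secured by the CO atmosphere and low temperature; and a geometrically pure alkene, secured in step 2. The acidic para-ester phenol is free for attack and the near-neutral medium should not epimerise the α-centre of the new ester.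

Step 4
Reactants: 10 methyl (2S)-2-[(2R)-1-methoxy-1-oxopropan-2-yl]-2,3-dihydro-1-benzofuran-5-carboxylate
Product: 11 (2S)-2-[(2S)-5-(hydroxymethyl)-2,3-dihydro-1-benzofuran-2-yl]propan-1-ol
Conditions: LiAlH4 (2.5 equiv), THF, −20 to 0 °C; aq. potassium sodium tartrate work-up
Reagents that add atoms: none
Why: Hydride reduction of both methyl esters by LiAlH4, fast enough at low temperature that the α-centre C1' is neither enolised nor lost by β-elimination of O1; no stereocentre is formed, and the C1' descriptor changes from R to S only because CH2OH ranks below C2 whereas CO2CH3 ranked above it.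

Step 5
Reactants: 11 (2S)-2-[(2S)-5-(hydroxymethyl)-2,3-dihydro-1-benzofuran-2-yl]propan-1-ol
Product: 12 (2S)-2-[(2S)-1-hydroxypropan-2-yl]-2,3-dihydro-1-benzofuran-5-carbaldehyde
Conditions: activated MnO2 (10 equiv), CH2Cl2, rt
Reagents that add atoms: none
Why: Chemoselective MnO2 oxidation: the electron-rich benzylic alcohol is oxidised to the aldehyde on the oxide surface while the saturated primary C2' alcohol is inert, and no stereocentre is touched.

Step 6
Reactants: 12 (2S)-2-[(2S)-1-hydroxypropan-2-yl]-2,3-dihydro-1-benzofuran-5-carbaldehyde; 13 (2E)-3-(4-hydroxyphenyl)prop-2-enoic acid (1.5 equiv)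
Product: 14 (2S)-2-[(2S)-5-formyl-2,3-dihydro-1-benzofuran-2-yl]propyl (2E)-3-(4-hydroxyphenyl)prop-2-enoate
Conditions: PPh3 (1.3 equiv), DIAD (1.3 equiv), THF, 0 °C to rt
Reagents that add atoms: none
Why: Mitsunobu esterification: the carboxylic acid of 13 is far more acidic than its phenol, so the carboxylate is the species alkylated by the activated primary C2' alcohol, substitution occurs at a non-stereogenic CH2 so C1' and C2 are untouched, and the aldehyde is a spectator.

Step 7
Reactants: 14 (2S)-2-[(2S)-5-formyl-2,3-dihydro-1-benzofuran-2-yl]propyl (2E)-3-(4-hydroxyphenyl)prop-2-enoate; 15 malonic acid (3 equiv)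
Product: 17 the target (2E)-3-{(2S)-2-[(2S)-1-{[(2E)-3-(4-hydroxyphenyl)prop-2-enoyl]oxy}propan-2-yl]-2,3-dihydro-1-benzofuran-5-yl}prop-2-enoic acid, via arylidenemalonic acid 16 (not isolated)
Conditions: pyridine, piperidine (0.1 equiv), 85 °C; then cold 1 M HCl
Reagents that add atoms: none
Why: Knoevenagel–Doebner condensation: the para-alkoxybenzaldehyde condenses with malonic acid under piperidine catalysis to arylidenemalonic acid 16, which decarboxylates in hot pyridine to the E-acrylic acid, while the coumarate ester and its free phenol tolerate the weakly basic medium and no stereocentre carries an acidic hydrogen.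

**Compound list**

1 | methyl 4-hydroxybenzoate | COC(=O)c1ccc(O)cc1 | starting material
2 | but-3-en-2-ol (racemic) | C=CC(C)O | starting material
3 | methyl 4-(but-3-en-2-yloxy)benzoate (racemic) | C=CC(C)Oc1ccc(C(=O)OC)cc1 | intermediate
4 | methyl 3-[(2E)-but-2-en-1-yl]-4-oxocyclohexa-1,5-diene-1-carboxylate (racemic ortho-dienone) | C/C=C/CC1C=C(C(=O)OC)C=CC1=O | intermediate
5 | methyl 3-[(2E)-but-2-en-1-yl]-4-hydroxybenzoate | C/C=C/Cc1cc(C(=O)OC)ccc1O | intermediate
6 | carbon monoxide | [C-]#[O+] | starting material
7 | methanol | CO | starting material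
8 | {(1R)-1-[(2S)-5-(methoxycarbonyl)-2,3-dihydro-1-benzofuran-2-yl]ethyl}palladium trifluoroacetate (bis(oxazoline) and CO ligands not drawn; Pd on C1' anti to O1) | C[C@@H]([Pd]OC(=O)C(F)(F)F)[C@@H]1Cc2cc(C(=O)OC)ccc2O1 | intermediate
9 | {(2R)-2-[(2S)-5-(methoxycarbonyl)-2,3-dihydro-1-benzofuran-2-yl]propanoyl}palladium trifluoroacetate (bis(oxazoline) and CO ligands not drawn) | C[C@@H](C(=O)[Pd]OC(=O)C(F)(F)F)[C@@H]1Cc2cc(C(=O)OC)ccc2O1 | intermediate
10 | methyl (2S)-2-[(2R)-1-methoxy-1-oxopropan-2-yl]-2,3-dihydro-1-benzofuran-5-carboxylate | C[C@@H](C(=O)OC)[C@@H]1Cc2cc(C(=O)OC)ccc2O1 | intermediate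
11 | (2S)-2-[(2S)-5-(hydroxymethyl)-2,3-dihydro-1-benzofuran-2-yl]propan-1-ol | C[C@@H](CO)[C@@H]1Cc2cc(CO)ccc2O1 | intermediate
12 | (2S)-2-[(2S)-1-hydroxypropan-2-yl]-2,3-dihydro-1-benzofuran-5-carbaldehyde | C[C@@H](CO)[C@@H]1Cc2cc(C=O)ccc2O1 | intermediate
13 | (2E)-3-(4-hydroxyphenyl)prop-2-enoic acid ((E)-4-hydroxycinnamic acid) | O=C(O)/C=C/c1ccc(O)cc1 | starting material
14 | (2S)-2-[(2S)-5-formyl-2,3-dihydro-1-benzofuran-2-yl]propyl (2E)-3-(4-hydroxyphenyl)prop-2-enoate | C[C@@H](COC(=O)/C=C/c1ccc(O)cc1)[C@@H]1Cc2cc(C=O)ccc2O1 | intermediate
15 | malonic acid (propanedioic acid) | O=C(O)CC(=O)O | starting material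
16 | 2-({(2S)-2-[(2S)-1-{[(2E)-3-(4-hydroxyphenyl)prop-2-enoyl]oxy}propan-2-yl]-2,3-dihydro-1-benzofuran-5-yl}methylidene)propanedioic acid | C[C@@H](COC(=O)/C=C/c1ccc(O)cc1)[C@@H]1Cc2cc(C=C(C(=O)O)C(=O)O)ccc2O1 | intermediate
17 | (2E)-3-{(2S)-2-[(2S)-1-{[(2E)-3-(4-hydroxyphenyl)prop-2-enoyl]oxy}propan-2-yl]-2,3-dihydro-1-benzofuran-5-yl}prop-2-enoic acid (CNP0224846.1) | C[C@@H](COC(=O)/C=C/c1ccc(O)cc1)[C@@H]1Cc2cc(/C=C/C(=O)O)ccc2O1 | target

**Step count and risks**

Total step count: 7. Longest linear sequence: 7 steps (1 to 17); compounds 2, 6, 7, 13 and 15 are used as purchased.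

Steps most likely to fail:

1. Step 3 (key step). The ligand may discriminate the alkene faces poorly, part of the material may react by syn-oxypalladation and so give the C1' epimer, or β-hydride elimination may outrun CO insertion. The fallback gives up catalyst-controlled induction in favour of a stereospecific racemic reaction followed by resolution. Starting from 5, the achiral chloride system (PdCl2 10 mol %, CuCl2 3 equiv, CO 1 atm, MeOH, rt), for which anti addition across internal alkenes is established, should give the anti diester as a racemate. This is 10 together with its enantiomer, methyl (2R)-2-[(2S)-1-methoxy-1-oxopropan-2-yl]-2,3-dihydro-1-benzofuran-5-carboxylate F1. Preparative chromatography on a cellulose tris(3,5-dimethylphenylcarbamate) stationary phase separates the two, and the route is rejoined at 10.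

2. Step 6. The phenol of 13, or of the product, may be O-alkylated in competition with the carboxylate, and the ester may be hard to free from phosphine oxide. The fallback replaces the redox condensation by a protected carboxyl activation. Starting from 13, acetylation (Ac2O, pyridine) gives (2E)-3-[4-(acetyloxy)phenyl]prop-2-enoic acid F2. Carbodiimide coupling of F2 with 12 (EDC·HCl, DMAP, CH2Cl2) gives (2S)-2-[(2S)-5-formyl-2,3-dihydro-1-benzofuran-2-yl]propyl (2E)-3-[4-(acetyloxy)phenyl]prop-2-enoate F3. Brief treatment with K2CO3 in MeOH at 0 °C should cleave only the aryl acetate, because the phenoxide that forms deactivates the cinnamate ester toward methanolysis, and the route is rejoined at 14.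

3. Step 2. The alkene geometry may erode (Z isomer through the axial-methyl transition state or by thermal isomerisation) and material may be lost by thermal ether cleavage; any Z alkene would be carried into the C1' epimer in step 3. The fallback fixes the geometry with a reagent instead of a transition state. Starting from 1, Blanc chloromethylation ortho to the hydroxyl (aq. formaldehyde, conc. HCl, HCl gas) gives methyl 3-(chloromethyl)-4-hydroxybenzoate F4. Acetylation (Ac2O, cat. H2SO4) gives methyl 4-(acetyloxy)-3-(chloromethyl)benzoate F5, which cannot form a quinone methide. Suzuki–Miyaura coupling of the benzylic chloride with (E)-prop-1-enylboronic acid (Pd(PPh3)4, K3PO4, THF, 60 °C) gives methyl 4-(acetyloxy)-3-[(2E)-but-2-en-1-yl]benzoate F6 with retention of the alkene geometry. K2CO3 in MeOH removes the acetate, and the route is rejoined at 5.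

**Further compounds**

F1 | step 3 | methyl (2R)-2-[(2S)-1-methoxy-1-oxopropan-2-yl]-2,3-dihydro-1-benzofuran-5-carboxylate (enantiomer of 10, formed with 10 as the racemate) | C[C@H](C(=O)OC)[C@H]1Cc2cc(C(=O)OC)ccc2O1
F2 | step 6 | (2E)-3-[4-(acetyloxy)phenyl]prop-2-enoic acid | CC(=O)Oc1ccc(/C=C/C(=O)O)cc1
F3 | step 6 | (2S)-2-[(2S)-5-formyl-2,3-dihydro-1-benzofuran-2-yl]propyl (2E)-3-[4-(acetyloxy)phenyl]prop-2-enoate | C[C@@H](COC(=O)/C=C/c1ccc(OC(C)=O)cc1)[C@@H]1Cc2cc(C=O)ccc2O1
F4 | step 2 | methyl 3-(chloromethyl)-4-hydroxybenzoate | COC(=O)c1ccc(O)c(CCl)c1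
F5 | step 2 | methyl 4-(acetyloxy)-3-(chloromethyl)benzoate | COC(=O)c1ccc(OC(C)=O)c(CCl)c1
F6 | step 2 | methyl 4-(acetyloxy)-3-[(2E)-but-2-en-1-yl]benzoate | C/C=C/Cc1cc(C(=O)OC)ccc1OC(C)=O
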